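**Strategy.** The tetrahydropyran ring (O1, C2 aryl, C3, C4 acetoxy, C5, C6 side chain) hides an aldol retron: the C4 oxygen is β to C2 and trans to the C6 side chain. The ring is therefore closed between C3 and C4 at the lactone oxidation level, by a SmI2-promoted intramolecular Reformatsky reaction of a β-(bromoacetoxy) aldehyde that carries only the C6 stereocentre, set by catalytic asymmetric allylation. This reductive union of two electrophilic carbons builds the ring and relays C6 to C4 through a samarium chelate in one operation. The lactone carbonyl then takes up the aryl group, and axial hydride delivery to the oxocarbenium ion sets C2.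

Key step: step 5

Remark: the ring numbering O1, C2 (aryl carbon), C3, C4 (oxygen-bearing carbon), C5, C6 (side-chain carbon) is used for all cyclic compounds, and the two phenolic starting materials are assumed to be commercial.

Step 1
Reactants: 1 4-(3-hydroxypropyl)-2-methoxyphenol (dihydroconiferyl alcohol)
Product: 2 3-[4-(benzyloxy)-3-methoxyphenyl]propan-1-ol
Conditions: BnBr, K2CO3, acetone, reflux
Reagents that add atoms: benzyl bromide, BrCc1ccccc1
Why: Williamson ether synthesis in which K2CO3 deprotonates only the more acidic phenol, so the primary alcohol stays free for the next step.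

Step 2
Reactants: 2 3-[4-(benzyloxy)-3-methoxyphenyl]propan-1-ol
Product: 4 (3S)-1-[4-(benzyloxy)-3-methoxyphenyl]hex-5-en-3-ol, via aldehyde 3 (not isolated)
Conditions: allyl acetate, [Ir(cod)Cl]2 (2.5 mol %), (R)-BINAP (5 mol %), 4-chloro-3-nitrobenzoic acid (10 mol %), Cs2CO3 (20 mol %), THF, 100 °C, sealed tube
Reagents that add atoms: allyl acetate, CC(=O)OCC=C
Why: Krische transfer-hydrogenative allylation, in which the iridium catalyst dehydrogenates the alcohol to aldehyde 3 and the chiral π-allyliridium C,O-benzoate complex allylates it, (R)-BINAP being the antipode expected to direct the allyl group to the Re face and so set the (S) carbinol centre (the future C6).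

Step 3
Reactants: 4 (3S)-1-[4-(benzyloxy)-3-methoxyphenyl]hex-5-en-3-ol
Product: 5 (3S)-1-[4-(benzyloxy)-3-methoxyphenyl]hex-5-en-3-yl bromoacetate
Conditions: BrCH2COBr, pyridine, CH2Cl2, 0 °C
Reagents that add atoms: bromoacetyl bromide, BrCC(Br)=O
Why: Nucleophilic acyl substitution of the acid bromide by the secondary alcohol with pyridine as base, which leaves the stereocentre untouched.

Step 4
Reactants: 5 (3S)-1-[4-(benzyloxy)-3-methoxyphenyl]hex-5-en-3-yl bromoacetate
Product: 7 (3S)-1-[4-(benzyloxy)-3-methoxyphenyl]-5-oxopentan-3-yl bromoacetate, via ozonide 6 (not isolated)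
Conditions: O3, CH2Cl2, −78 °C (Sudan Red 7B end point); then Me2S, −78 °C to rt; used crude at once
Reagents that add atoms: ozone, [O-][O+]=O
Why: Ozonolysis with reductive work-up, in which ozone should react with the terminal alkene faster than with the alkoxyarenes (hence the indicator end point) and dimethyl sulfide reduces ozonide 6 to the aldehyde, which is not stored because β-acyloxy aldehydes eliminate readily.

Step 5
Reactants: 7 (3S)-1-[4-(benzyloxy)-3-methoxyphenyl]-5-oxopentan-3-yl bromoacetate
Product: 9 (4S,6S)-6-{2-[4-(benzyloxy)-3-methoxyphenyl]ethyl}-4-hydroxytetrahydro-2H-pyran-2-one, via samarium enolate 8 (not isolated)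
Conditions: SmI2 (2.2 equiv), THF, −78 °C, slow addition of 7 at high dilution; 0.1 M HCl, 0 °C
Reagents that add atoms: none
Why: Two single-electron transfers from SmI2 to the C–Br bond give the ester enolate 8 of trivalent samarium, whose metal also binds the aldehyde oxygen, and the enolate carbon then adds to the aldehyde carbon to forge the C3–C4 bond of lactone 9. The closest known reaction type is the SmI2-promoted intramolecular Reformatsky reaction of β-(bromoacetoxy) aldehydes, a reductive union of two carbons that are both electrophilic in the precursor. The six-membered ring closes in the 6-(enolendo)-exo-trig mode. The new C4 stereocentre is controlled by the C6 stereocentre through a chelated chair-like transition state in which the side chain is equatorial and the aldehyde oxygen must be axial to reach the samarium on the enolate oxygen, which should place the hydroxyl trans to the side chain (4S). The step needs 1,3-diastereoselectivity and reduction of the C–Br bond before the aldehyde: the short ester tether, which forces an endocyclic enolate and a bicyclic chelate, secures the first, and the activated α-bromo ester, reduced far faster than an aliphatic aldehyde by SmI2 in THF without HMPA at −78 °C, secures the second.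

Step 6
Reactants: 10 5-bromo-2-hydroxy-3-methoxybenzaldehyde
Product: 12 5-bromo-3-methoxybenzene-1,2-diol, via aryl formate 11 (not isolated)
Conditions: 30% H2O2, NaOH, H2O, rt, N2; then HCl
Reagents that add atoms: hydrogen peroxide, OO
Why: Dakin oxidation, in which hydroperoxide adds to the ortho-hydroxy aldehyde, the electron-rich aryl group migrates to oxygen to give formate 11, and the basic medium hydrolyses it to the catechol.

Step 7
Reactants: 12 5-bromo-3-methoxybenzene-1,2-diol
Product: 13 1,2-bis(benzyloxy)-5-bromo-3-methoxybenzene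
Conditions: BnBr, K2CO3, DMF, 60 °C, argon
Reagents that add atoms: benzyl bromide, BrCc1ccccc1
Why: Double Williamson ether synthesis of the catechol, run under argon because the free catechol is air-sensitive in base.

Step 8
Reactants: 13 1,2-bis(benzyloxy)-5-bromo-3-methoxybenzene and 9 (4S,6S)-6-{2-[4-(benzyloxy)-3-methoxyphenyl]ethyl}-4-hydroxytetrahydro-2H-pyran-2-one
Product: 15 (4S,6S)-2-[3,4-bis(benzyloxy)-5-methoxyphenyl]-6-{2-[4-(benzyloxy)-3-methoxyphenyl]ethyl}tetrahydro-2H-pyran-2,4-diol, via aryllithium 14 (not isolated)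
Conditions: 13 (2.4 equiv), n-BuLi (2.3 equiv), THF, −78 °C; then 9, −78 °C; NH4Cl (aq)
Reagents that add atoms: none
Why: Bromine–lithium exchange gives aryllithium 14, one equivalent of which is consumed by the C4 hydroxyl group while a second adds once to the lactone carbonyl (organolithium addition to a lactone, the tetrahedral lithium hemiketal alkoxide being stable at −78 °C); the new C2 centre is a hemiketal and is erased in the next step.

Step 9
Reactants: 15 (4S,6S)-2-[3,4-bis(benzyloxy)-5-methoxyphenyl]-6-{2-[4-(benzyloxy)-3-methoxyphenyl]ethyl}tetrahydro-2H-pyran-2,4-diol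
Product: 17 (2S,4S,6S)-2-[3,4-bis(benzyloxy)-5-methoxyphenyl]-6-{2-[4-(benzyloxy)-3-methoxyphenyl]ethyl}tetrahydro-2H-pyran-4-ol, via oxocarbenium ion 16 (not isolated)
Conditions: Et3SiH, CF3CO2H, CH2Cl2, −40 °C; NaHCO3 (aq)
Reagents that add atoms: none
Why: Ionic hydrogenation of the lactol, in which acid ionises the hemiketal to the aryl-stabilised oxocarbenium ion 16 and triethylsilane delivers hydride along the axial trajectory of the half-chair that holds the C6 side chain pseudo-equatorial and the C4 hydroxyl pseudo-axial, so the aryl group should end equatorial and C2 cis to C6 (2S).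

Step 10
Reactants: 17 (2S,4S,6S)-2-[3,4-bis(benzyloxy)-5-methoxyphenyl]-6-{2-[4-(benzyloxy)-3-methoxyphenyl]ethyl}tetrahydro-2H-pyran-4-ol
Product: 18 (2S,4S,6S)-2-[3,4-bis(benzyloxy)-5-methoxyphenyl]-6-{2-[4-(benzyloxy)-3-methoxyphenyl]ethyl}tetrahydro-2H-pyran-4-yl acetate
Conditions: Ac2O, pyridine, DMAP (cat.), CH2Cl2, rt
Reagents that add atoms: acetic anhydride, CC(=O)OC(C)=O
Why: DMAP-catalysed acylation of the axial secondary alcohol, the only free nucleophilic group, with retention at C4.

Step 11
Reactants: 18 (2S,4S,6S)-2-[3,4-bis(benzyloxy)-5-methoxyphenyl]-6-{2-[4-(benzyloxy)-3-methoxyphenyl]ethyl}tetrahydro-2H-pyran-4-yl acetate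
Product: 19 (2S,4S,6S)-2-(3,4-dihydroxy-5-methoxyphenyl)-6-[2-(4-hydroxy-3-methoxyphenyl)ethyl]tetrahydro-2H-pyran-4-yl acetate
Conditions: H2 (1 atm), 10% Pd/C, EtOAc, rt; work-up under argon
Reagents that add atoms: none
Why: Catalytic hydrogenolysis should cleave the three aryl benzyl ethers faster than the cyclic benzylic C2–O1 bond under neutral conditions in EtOAc, and the acetate is inert to it.

**Compound list**

1 | 4-(3-hydroxypropyl)-2-methoxyphenol (dihydroconiferyl alcohol) | COc1cc(CCCO)ccc1O | starting material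
2 | 3-[4-(benzyloxy)-3-methoxyphenyl]propan-1-ol | COc1cc(CCCO)ccc1OCc2ccccc2 | intermediate
3 | aldehyde: 3-[4-(benzyloxy)-3-methoxyphenyl]propanal | COc1cc(CCC=O)ccc1OCc2ccccc2 | intermediate
4 | (3S)-1-[4-(benzyloxy)-3-methoxyphenyl]hex-5-en-3-ol | COc1cc(CC[C@H](O)CC=C)ccc1OCc2ccccc2 | intermediate
5 | (3S)-1-[4-(benzyloxy)-3-methoxyphenyl]hex-5-en-3-yl bromoacetate | COc1cc(CC[C@H](OC(=O)CBr)CC=C)ccc1OCc2ccccc2 | intermediate
6 | ozonide: (2S)-4-[4-(benzyloxy)-3-methoxyphenyl]-1-(1,2,4-trioxolan-3-yl)butan-2-yl bromoacetate (both epimers at the trioxolane carbon) | COc1cc(CC[C@H](OC(=O)CBr)CC2OCOO2)ccc1OCc3ccccc3 | intermediate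
7 | (3S)-1-[4-(benzyloxy)-3-methoxyphenyl]-5-oxopentan-3-yl bromoacetate | COc1cc(CC[C@H](OC(=O)CBr)CC=O)ccc1OCc2ccccc2 | intermediate
8 | samarium enolate: diiodosamarium O-enolate of the acetate ester of 7 (trivalent samarium) | COc1cc(CC[C@H](OC(=C)O[Sm](I)I)CC=O)ccc1OCc2ccccc2 | intermediate
9 | (4S,6S)-6-{2-[4-(benzyloxy)-3-methoxyphenyl]ethyl}-4-hydroxytetrahydro-2H-pyran-2-one | COc1cc(CC[C@H]2C[C@H](O)CC(=O)O2)ccc1OCc3ccccc3 | intermediate
10 | 5-bromo-2-hydroxy-3-methoxybenzaldehyde | COc1cc(Br)cc(C=O)c1O | starting material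
11 | aryl formate: 5-bromo-2-hydroxy-3-methoxyphenyl formate | COc1cc(Br)cc(OC=O)c1O | intermediate
12 | 5-bromo-3-methoxybenzene-1,2-diol | COc1cc(Br)cc(O)c1O | intermediate
13 | 1,2-bis(benzyloxy)-5-bromo-3-methoxybenzene | COc1cc(Br)cc(OCc2ccccc2)c1OCc3ccccc3 | intermediate
14 | aryllithium: [3,4-bis(benzyloxy)-5-methoxyphenyl]lithium | COc1cc([Li])cc(OCc2ccccc2)c1OCc3ccccc3 | intermediate
15 | (4S,6S)-2-[3,4-bis(benzyloxy)-5-methoxyphenyl]-6-{2-[4-(benzyloxy)-3-methoxyphenyl]ethyl}tetrahydro-2H-pyran-2,4-diol (lactol, C2 unassigned, in equilibrium with the open hydroxy ketone) | COc1cc(CC[C@H]2C[C@H](O)CC(O)(c3cc(OCc4ccccc4)c(OCc5ccccc5)c(OC)c3)O2)ccc1OCc6ccccc6 | intermediate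
16 | oxocarbenium ion: (4S,6S)-2-[3,4-bis(benzyloxy)-5-methoxyphenyl]-6-{2-[4-(benzyloxy)-3-methoxyphenyl]ethyl}-4-hydroxy-3,4,5,6-tetrahydropyrylium | COc1cc(CC[C@H]2C[C@H](O)CC(c3cc(OCc4ccccc4)c(OCc5ccccc5)c(OC)c3)=[O+]2)ccc1OCc6ccccc6 | intermediate
17 | (2S,4S,6S)-2-[3,4-bis(benzyloxy)-5-methoxyphenyl]-6-{2-[4-(benzyloxy)-3-methoxyphenyl]ethyl}tetrahydro-2H-pyran-4-ol | COc1cc(CC[C@H]2C[C@H](O)C[C@@H](c3cc(OCc4ccccc4)c(OCc5ccccc5)c(OC)c3)O2)ccc1OCc6ccccc6 | intermediate
18 | (2S,4S,6S)-2-[3,4-bis(benzyloxy)-5-methoxyphenyl]-6-{2-[4-(benzyloxy)-3-methoxyphenyl]ethyl}tetrahydro-2H-pyran-4-yl acetate | COc1cc(CC[C@H]2C[C@H](OC(C)=O)C[C@@H](c3cc(OCc4ccccc4)c(OCc5ccccc5)c(OC)c3)O2)ccc1OCc6ccccc6 | intermediate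
19 | (2S,4S,6S)-2-(3,4-dihydroxy-5-methoxyphenyl)-6-[2-(4-hydroxy-3-methoxyphenyl)ethyl]tetrahydro-2H-pyran-4-yl acetate | COc1cc(CC[C@H]2C[C@H](OC(C)=O)C[C@@H](c3cc(O)c(O)c(OC)c3)O2)ccc1O | target

**Step count.** Total: 11 steps. Longest linear sequence: 9 steps (steps 1 to 5 and 8 to 11); steps 6 and 7 make the aryl bromide.

**Steps most likely to fail**

Step 5 (key step). The samarium enolate may be protonated before it cyclises, the aldehyde may undergo pinacol-type coupling or lose the acyloxy group by β-elimination, or the chelate may be too loose for high 1,3-induction. The fallback sets out from alcohol 4. Esterification with acryloyl chloride (Et3N, CH2Cl2, 0 °C) gives the acrylate F1, and ring-closing metathesis (second-generation Grubbs catalyst, CH2Cl2, reflux) gives the dihydropyranone F2. Nucleophilic epoxidation (H2O2, NaOH, MeOH, 0 °C) should occur anti to the C6 side chain and give the epoxy lactone F3. Reductive opening at the α-carbon with (PhSe)2, NaBH4 and AcOH in EtOH then gives the trans β-hydroxy lactone, and the fallback comes back to the route at 9.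

Step 8. The C4 lithium alkoxide may trigger enolisation or retro-aldol cleavage of the lactone, or the aryllithium may be consumed as a base without adding. The fallback sets out from 9. Silylation (TESCl, imidazole, CH2Cl2, 0 °C) gives the silyl ether F4, and addition of aryllithium 14 (1.2 equiv, THF, −78 °C) gives the silylated lactol F5. Cleavage of the silyl ether (AcOH/THF/H2O, rt) brings the fallback back to the route at 15.

Step 9. The oxocarbenium ion may lose a C3 proton and then the C4 oxygen, or the electron-rich benzylic C2–O1 bond of the product may ionise again and be reduced with ring opening. The fallback sets out from 15. NaBH4 (MeOH, 0 °C) reduces the open hydroxy ketone tautomer to the triol F6 as both benzylic epimers. Catalytic camphorsulfonic acid in CH2Cl2 should then ionise only the electron-rich benzylic alcohol, and the distal secondary hydroxyl (the future O1) closes the ring reversibly, so the 2,6-cis isomer with both carbon substituents equatorial is expected to accumulate under thermodynamic control. The fallback comes back to the route at 17.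

**Further compounds**

F1 | step 5 | (3S)-1-[4-(benzyloxy)-3-methoxyphenyl]hex-5-en-3-yl acrylate | COc1cc(CC[C@H](OC(=O)C=C)CC=C)ccc1OCc2ccccc2
F2 | step 5 | (6S)-6-{2-[4-(benzyloxy)-3-methoxyphenyl]ethyl}-5,6-dihydro-2H-pyran-2-one | COc1cc(CC[C@H]2CC=CC(=O)O2)ccc1OCc3ccccc3
F3 | step 5 | (3S,4S,6S)-6-{2-[4-(benzyloxy)-3-methoxyphenyl]ethyl}-3,4-epoxytetrahydro-2H-pyran-2-one (epoxide anti to the side chain) | COc1cc(CC[C@H]2C[C@@H]3O[C@@H]3C(=O)O2)ccc1OCc4ccccc4
F4 | step 8 | (4S,6S)-6-{2-[4-(benzyloxy)-3-methoxyphenyl]ethyl}-4-[(triethylsilyl)oxy]tetrahydro-2H-pyran-2-one | COc1cc(CC[C@H]2C[C@H](O[Si](CC)(CC)CC)CC(=O)O2)ccc1OCc3ccccc3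
F5 | step 8 | (4S,6S)-2-[3,4-bis(benzyloxy)-5-methoxyphenyl]-6-{2-[4-(benzyloxy)-3-methoxyphenyl]ethyl}-4-[(triethylsilyl)oxy]tetrahydro-2H-pyran-2-ol (C2 unassigned) | COc1cc(CC[C@H]2C[C@H](O[Si](CC)(CC)CC)CC(O)(c3cc(OCc4ccccc4)c(OCc5ccccc5)c(OC)c3)O2)ccc1OCc6ccccc6
F6 | step 9 | (3S,5S)-1-[3,4-bis(benzyloxy)-5-methoxyphenyl]-7-[4-(benzyloxy)-3-methoxyphenyl]heptane-1,3,5-triol (both C1 epimers) | COc1cc(CC[C@H](O)C[C@H](O)CC(O)c2cc(OCc3ccccc3)c(OCc4ccccc4)c(OC)c2)ccc1OCc5ccccc5
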